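You read at 50 h, so I want what the excess depends on at that moment, and the order in [coupling partner] comes first.

| setting | midnight | dusk | noon | east | south | south-west | west |
|---|---|---|---|---|---|---|---|
| left-handed substrate | 20 mM | 20 mM | 30 mM | 20 mM | 20 mM | 20 mM | 20 mM |
| right-handed substrate | 20 mM | 20 mM | 30 mM | 20 mM | 20 mM | 20 mM | 20 mM |
| coupling partner | 84 mM | 130 mM | 60 mM | 60.0 mM | 60.0 mM | 60.0 mM | 60.0 mM |
| temperature | 35 °C | 68 °C | 35 °C | 40 °C | 80 °C | 20 °C | 60 °C |
| remark | run made earlier | run made earlier | run made earlier |  |  |  |  |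
| time |  |  |  | 50 h | 50 h | 50 h | 50 h |

| run | time / h | left-handed product / % | right-handed product / % |
|---|---|---|---|
| midnight | 1.50 | 0.3 | 0 |
| midnight | 5.00 | 2.2 | 0.2 |
| midnight | 8.00 | 2.3 | 0.8 |
| midnight | 12.0 | 3.4 | 0.4 |
| midnight | 20.0 | 6.1 | 1.0 |
| midnight | 25.0 | 6.4 | 0.8 |
| midnight | 30.0 | 8.3 | 1.2 |
| dusk | 1.00 | 5.0 | 1.9 |
| dusk | 2.00 | 8.8 | 3.0 |
| dusk | 3.00 | 12.8 | 4.7 |
| dusk | 4.00 | 15.7 | 5.9 |
| dusk | 5.00 | 18.1 | 6.9 |
| dusk | 6.00 | 19.8 | 8.0 |
| dusk | 8.00 | 24.0 | 8.9 |
| noon | 6.00 | 1.3 | 0.5 |
| noon | 12.0 | 2.7 | 0.3 |
| noon | 20.0 | 4.1 | 0.8 |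
| noon | 25.0 | 5.6 | 0.8 |
| noon | 30.0 | 5.8 | 0.7 |

(scatter of a reading: 0.3 percentage points)

- coupling partner is single-handed; left-handed substrate and right-handed substrate are mirror images of each other, charged as a racemate, each of them at the stated concentration
- an excess is the difference of the two amounts in percent of their sum
- an excess is below zero if the other one leads
- the handed part of coupling partner does not stay in what it makes, so the products of the two hands are mirror images too

1. the flask with the highest excess of left-handed product over right-handed product ("all alike" if they lie within 1.5 percentage points) (east / south / south-west / west / all alike)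
2. excess of left-handed product over right-handed product at the end, east
3. excess of left-handed product over right-handed product at the end, south
4. excess of left-handed product over right-handed product at the end, south-west
5. excess of left-handed product over right-handed product at the end, west

At 30.0 h, left-handed product in midnight over noon is 1.43, and [coupling partner] in midnight over noon is 1.40, so I take the rate as first-order in [coupling partner]. Right-handed product is too small to test this, but if it behaves alike, [coupling partner] cancels from the ratio of the two products.

That ratio, left-handed product over right-handed product, is what I carry as the selectivity factor s. The last 3 midnight readings give 6.93 at 35 °C, and the last dusk reading gives 2.70 at 68 °C. An excess is then (s − 1)/(s + 1).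

I draw ln s straight through these two temperatures, which stretches the line beyond them for south and south-west. My factors are 6.01 for east, 1.91 for south, 10.7 for south-west and 3.39 for west. The excesses are 71.5%, 31.3%, 82.8% and 54.4%, so I say south-west.

Your forecast also names south-west, with 70%, 28%, 84% and 47% in the same order, on the ground that “The coldest flask has the highest excess”. We differ most on south and west, where mine stand higher.

The flasks give 70.3%, 33.7%, 84.8% and 53.2%, with south-west highest.

    coupling partner + left-handed substrate → left-handed product (k = 4.90 × 10⁻⁴ L mol⁻¹ s⁻¹, Ea = 63.0 kJ mol⁻¹)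
    coupling partner + right-handed substrate → right-handed product (k = 2.40 × 10⁻⁴ L mol⁻¹ s⁻¹, Ea = 89.0 kJ mol⁻¹)
    left-handed substrate ⇌ right-handed substrate (k = 2.50 × 10⁻⁴ s⁻¹, Ea = 115 kJ mol⁻¹)
    coupling partner → decomposed reagent (k = 1.40 × 10⁻⁵ s⁻¹, Ea = 111 kJ mol⁻¹)
    coupling partner ⇌ dormant form (K = 0.650, k = 7.20 × 10⁻⁶ s⁻¹, Ea = 125 kJ mol⁻¹, ΔH = −26.0 kJ mol⁻¹)
    2 coupling partner → self-condensation product (k = 1.70 × 10⁻⁴ L mol⁻¹ s⁻¹, Ea = 70.0 kJ mol⁻¹)
    (constants at 80 °C)

South and west stand 5.7 percentage points and 6.2 points above your forecast. South-west with 15 mM of coupling partner gives 85.1%, and south-west with its own charge but kept at 35 °C gives 74.6%, where my midnight factor 6.93 reckons 74.8%. In south, by 25.0 h, left-handed product reaches 27.6% and right-handed product 13.7% while coupling partner falls to 6.69% of its own charge and decomposed reagent reaches 20.5 mM. By 50.0 h, south has coupling partner at 2.48% of its own charge and left-handed product at 30.6%.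

The runs were generated by integration for an exercise; scatter was added.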